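**Retrosynthetic overview**
1. Quinone methide ring (formed last): target ⇐ triaryl carbinol carrying 4-methoxyphenyl groups, by O-demethylation and loss of water, the dehydration assumed in nature.
2. Carbinol ⇐ methyl 2-alkynyl-6-aryl-3-methylbenzoate + 2 × 4-methoxyphenyllithium (the ester carbon becomes the central sp2 carbon).
3. Aryl–alkyne bond ⇐ Sonogashira coupling of the triflate of a methyl 6-aryl-3-methylsalicylate with 4-ethynylanisole.
4. Ring A (formed first, the only ring built from acyclic material) ⇐ methyl 3-oxopentanoate + 4-methoxycinnamaldehyde by Michael addition / aldol condensation / aromatisation, a polyketide-style closure to a salicylate; the anisyl rings are bought.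
5. Ring order: ring A (step 1) → quinone methide ring (step 5).

Assumption: the SMILES holds no stereocentre and no defined axis, so the target is made as the achiral compound it describes; ring A is taken to arise in nature by polyketide-type aldol condensation/aromatisation and the quinone methide ring by loss of water from a triaryl carbinol.

**Step 1**
Reactants: 1 methyl 3-oxopentanoate; 2 (E)-3-(4-methoxyphenyl)prop-2-enal (4-methoxycinnamaldehyde)
Product: 5 methyl 2-hydroxy-6-(4-methoxyphenyl)-3-methylbenzoate, via Michael adduct 3 (not isolated), via cyclohexenone 4 (not isolated)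
Conditions: rac-α,α-diphenylprolinol trimethylsilyl ether (10 mol %), PhCO2H (10 mol %), toluene, rt; then p-TsOH·H2O (20 mol %), 80 °C; then DDQ (1.3 equiv), 100 °C
Reagents that add atoms: none
Why: Proposed new method: iminium-activated Michael addition of the β-keto ester to the enal, acid-catalysed intramolecular aldol condensation of the ethyl ketone onto the aldehyde (a Robinson-type [3+3] annulation that mirrors polyketide aldol ring closure) and DDQ dehydrogenation of the enolisable β-keto ester cyclohexenone to the salicylate are each known reaction types and are telescoped here in one pot, the closest known reaction being the organocatalytic Michael/aldol cyclohexenone synthesis from β-keto esters and enals; both transient stereocentres are erased on aromatisation, so none has to be controlled.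

**Step 2**
Reactants: 5 methyl 2-hydroxy-6-(4-methoxyphenyl)-3-methylbenzoate
Product: 6 methyl 6-(4-methoxyphenyl)-3-methyl-2-(trifluoromethylsulfonyloxy)benzoate
Conditions: Tf2O (1.3 equiv), pyridine, CH2Cl2, 0 °C → rt
Reagents that add atoms: trifluoromethanesulfonic anhydride (Tf2O), O=S(=O)(OS(=O)(=O)C(F)(F)F)C(F)(F)F
Why: O-sulfonylation (triflation) of the salicylate phenol is routine even when the OH is hydrogen-bonded to the ortho ester, and the ester and anisole are inert to Tf2O/pyridine; no stereocentre is involved.

**Step 3**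
Reactants: 6 methyl 6-(4-methoxyphenyl)-3-methyl-2-(trifluoromethylsulfonyloxy)benzoate; 7 1-ethynyl-4-methoxybenzene (4-ethynylanisole)
Product: 8 methyl 6-(4-methoxyphenyl)-2-[(4-methoxyphenyl)ethynyl]-3-methylbenzoate
Conditions: PdCl2(PPh3)2 (5 mol %), CuI (10 mol %), Et3N, DMF, 80 °C, slow addition of 7
Reagents that add atoms: none
Why: Sonogashira coupling, in which the ortho ester activates the triflate toward oxidative addition to zerovalent palladium and the rod-shaped copper acetylide tolerates the two flanking substituents; no stereocentre is involved.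

**Step 4**
Reactants: 8 methyl 6-(4-methoxyphenyl)-2-[(4-methoxyphenyl)ethynyl]-3-methylbenzoate; 9 1-bromo-4-methoxybenzene (4-bromoanisole)
Product: 12 [6-(4-methoxyphenyl)-2-[(4-methoxyphenyl)ethynyl]-3-methylphenyl]bis(4-methoxyphenyl)methanol, via (4-methoxyphenyl)lithium 10 (not isolated), via diaryl ketone 11 (not isolated)
Conditions: 9 (4.4 equiv), n-BuLi (4.2 equiv), THF, −78 °C; then 8, −78 °C → rt; then H2O
Reagents that add atoms: none
Why: bromine–lithium exchange followed by double addition of the aryllithium to the ester (acyl substitution to the ketone, then 1,2-addition) gives the tertiary carbinol, the slim alkynyl neighbour leaving the carbonyl accessible; the new carbinol carbon carries two identical aryl groups and is not stereogenic.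

**Step 5**
Reactants: 12 [6-(4-methoxyphenyl)-2-[(4-methoxyphenyl)ethynyl]-3-methylphenyl]bis(4-methoxyphenyl)methanol
Product: 14 Selaginellin U (4-[[6-(4-hydroxyphenyl)-2-[(4-hydroxyphenyl)ethynyl]-3-methylphenyl](4-hydroxyphenyl)methylidene]cyclohexa-2,5-dien-1-one), via triarylmethyl cation 13 (not isolated)
Conditions: BBr3 (10 equiv), CH2Cl2, −78 °C → rt; then H2O, 0 °C
Reagents that add atoms: none
Why: BBr3 Lewis-acid cleavage of the three aryl methyl ethers also ionises the carbinol, and on hydrolysis the hydroxy-substituted trityl cation loses a phenolic proton to give the p-quinone methide (fuchsone formation, the biogenetic-type dehydration); no stereocentre is formed.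

**Compound list**
1 | methyl 3-oxopentanoate | CCC(=O)CC(=O)OC | starting material
2 | (E)-3-(4-methoxyphenyl)prop-2-enal | COc1ccc(/C=C/C=O)cc1 | starting material
3 | methyl 3-(4-methoxyphenyl)-5-oxo-2-propanoylpentanoate (Michael adduct; racemic diastereomer mixture, may sit as its cyclic hemiacetal) | CCC(=O)C(C(=O)OC)C(CC=O)c1ccc(OC)cc1 | intermediate
4 | methyl 6-(4-methoxyphenyl)-3-methyl-2-oxocyclohex-3-ene-1-carboxylate (racemic, cis/trans mixture) | COC(=O)C1C(=O)C(C)=CCC1c1ccc(OC)cc1 | intermediate
5 | methyl 2-hydroxy-6-(4-methoxyphenyl)-3-methylbenzoate | COC(=O)c1c(O)c(C)ccc1-c1ccc(OC)cc1 | intermediate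
6 | methyl 6-(4-methoxyphenyl)-3-methyl-2-(trifluoromethylsulfonyloxy)benzoate | COC(=O)c1c(OS(=O)(=O)C(F)(F)F)c(C)ccc1-c1ccc(OC)cc1 | intermediate
7 | 1-ethynyl-4-methoxybenzene | C#Cc1ccc(OC)cc1 | starting material
8 | methyl 6-(4-methoxyphenyl)-2-[(4-methoxyphenyl)ethynyl]-3-methylbenzoate | COC(=O)c1c(C#Cc2ccc(OC)cc2)c(C)ccc1-c1ccc(OC)cc1 | intermediate
9 | 1-bromo-4-methoxybenzene | COc1ccc(Br)cc1 | starting material
10 | (4-methoxyphenyl)lithium | [Li]c1ccc(OC)cc1 | intermediate
11 | [6-(4-methoxyphenyl)-2-[(4-methoxyphenyl)ethynyl]-3-methylphenyl](4-methoxyphenyl)methanone | COc1ccc(cc1)C(=O)c1c(C#Cc2ccc(OC)cc2)c(C)ccc1-c1ccc(OC)cc1 | intermediate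
12 | [6-(4-methoxyphenyl)-2-[(4-methoxyphenyl)ethynyl]-3-methylphenyl]bis(4-methoxyphenyl)methanol | COc1ccc(cc1)C(O)(c1ccc(OC)cc1)c1c(C#Cc2ccc(OC)cc2)c(C)ccc1-c1ccc(OC)cc1 | intermediate
13 | [6-(4-hydroxyphenyl)-2-[(4-hydroxyphenyl)ethynyl]-3-methylphenyl]bis(4-hydroxyphenyl)methylium (O-protonated target) | Cc1ccc(-c2ccc(O)cc2)c([C+](c2ccc(O)cc2)c2ccc(O)cc2)c1C#Cc1ccc(O)cc1 | intermediate
14 | Selaginellin U | Cc1ccc(-c2ccc(O)cc2)c(C(=C2C=CC(=O)C=C2)c2ccc(O)cc2)c1C#Cc1ccc(O)cc1 | target

**Totals**
Total step count: 5. Longest linear sequence: 5 steps (1 + 2 → 5 → 6 → 8 → 12 → 14).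

**Steps most likely to fail**

Step 1 is the most exposed. The Michael adduct may divert to a 4H-pyran, the aldol condensation may stall, or DDQ may over-oxidise. The fallback sets out from 1 and comes back at 5, and replaces the oxidative annulation by a Lewis-acid [3+3] cyclocondensation at the correct oxidation level. Me3SiCl/Et3N converts 1 into methyl 3-(trimethylsilyloxy)pent-2-enoate F1, and LDA then Me3SiCl at −78 °C gives 1-methoxy-1,3-bis(trimethylsilyloxy)penta-1,3-diene F2. The partner is made from bought 4′-methoxyacetophenone: Claisen formylation (HCO2Me, NaOMe) gives sodium 3-(4-methoxyphenyl)-3-oxoprop-1-en-1-olate F3, and HC(OMe)3/MeOH with catalytic H2SO4 gives 3,3-dimethoxy-1-(4-methoxyphenyl)propan-1-one F4. TiCl4 in CH2Cl2 (−78 → 20 °C) joins the terminal diene carbon of F2 to the acetal carbon of F4 and the central carbon to the aryl ketone; loss of methanol and water aromatises directly to salicylate 5.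

Step 3 may be slow because the triflate is flanked on both sides, with triflate hydrolysis and alkyne homocoupling as competitors. The fallback sets out from 6 and comes back at 8, and builds the alkyne in two stages so that the hindered bond is made with the smallest possible alkyne. Coupling 6 with ethynyltrimethylsilane (PdCl2(PPh3)2, CuI, Et3N, DMF, 70 °C) gives methyl 6-(4-methoxyphenyl)-3-methyl-2-[(trimethylsilyl)ethynyl]benzoate F5. K2CO3/MeOH removes silicon to give methyl 2-ethynyl-6-(4-methoxyphenyl)-3-methylbenzoate F6. A second Sonogashira coupling of F6 with 4-iodoanisole at rt, where the electrophile is unhindered, gives 8.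

Step 5 carries the risk that BBr3 or the HBr formed adds to the electron-rich diarylalkyne, or that the cation is trapped before it collapses. The fallback sets out from 12 and comes back at 14, and separates ether cleavage from dehydration without any Lewis acid. NaSEt (10 equiv) in DMF at 130 °C cleaves the three methyl ethers by SN2 attack at methyl and gives, after neutral work-up, [6-(4-hydroxyphenyl)-2-[(4-hydroxyphenyl)ethynyl]-3-methylphenyl]bis(4-hydroxyphenyl)methanol F7. Brief treatment of F7 with AcOH at rt removes water and gives 14.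

**Further compounds**
F1 | step 1 | methyl 3-(trimethylsilyloxy)pent-2-enoate (E/Z mixture) | CCC(O[Si](C)(C)C)=CC(=O)OC
F2 | step 1 | 1-methoxy-1,3-bis(trimethylsilyloxy)penta-1,3-diene (E/Z mixture) | CC=C(O[Si](C)(C)C)C=C(OC)O[Si](C)(C)C
F3 | step 1 | sodium 3-(4-methoxyphenyl)-3-oxoprop-1-en-1-olate | COc1ccc(cc1)C(=O)C=C[O-].[Na+]
F4 | step 1 | 3,3-dimethoxy-1-(4-methoxyphenyl)propan-1-one | COc1ccc(cc1)C(=O)CC(OC)OC
F5 | step 3 | methyl 6-(4-methoxyphenyl)-3-methyl-2-[(trimethylsilyl)ethynyl]benzoate | COC(=O)c1c(C#C[Si](C)(C)C)c(C)ccc1-c1ccc(OC)cc1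
F6 | step 3 | methyl 2-ethynyl-6-(4-methoxyphenyl)-3-methylbenzoate | COC(=O)c1c(C#C)c(C)ccc1-c1ccc(OC)cc1
F7 | step 5 | [6-(4-hydroxyphenyl)-2-[(4-hydroxyphenyl)ethynyl]-3-methylphenyl]bis(4-hydroxyphenyl)methanol | Cc1ccc(-c2ccc(O)cc2)c(C(O)(c2ccc(O)cc2)c2ccc(O)cc2)c1C#Cc1ccc(O)cc1
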